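**Retrosynthetic overview**
- The target is opened to a chiral 2,3-dihydrofuran, in which the C7 oxygen is tied up as a cyclic enol ether, plus a fumarate-derived acylketene.
- Both target rings are formed in one pot: acylketene [4+2] onto the enol ether (pyran ring), then a transannular enolate aldol (carbocycle), then acid to open the acetal, dehydrate and free the acid.
- The dihydrofuran comes from a lactol, made by a copper–bisoxazoline Mukaiyama aldol of an ester silyl ketene acetal with biacetyl; this sets C7 and C8.
- The ester alcohol comes from (S)-1-bromo-2-methylbutane via the methyl ketone and an enzymatic reduction.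
- Ring order: temporary tetrahydrofuran acetal first, then pyran ring and carbocycle together.

Assumption: methyl 4,4-dimethoxybutanoate, mono-tert-butyl fumarate and the (R,R)-tBu-box ligand are purchased; the lactol is carried forward as its anomeric mixture.

**Step 1**
Reactants: 1 (S)-1-bromo-2-methylbutane; 2 N-methoxy-N-methylacetamide
Product: 4 (S)-4-methylhexan-2-one, via (S)-2-methylbutylmagnesium bromide 3 (not isolated)
Conditions: Mg, THF, reflux; then 2, 0 °C; aq. HCl
Reagents that add atoms: N-methoxy-N-methylacetamide (2), CC(=O)N(C)OC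
Why: Weinreb ketone synthesis; the Grignard adds once to the chelating amide, and the stereocentre is beta to magnesium so it cannot racemise.

**Step 2**
Reactants: 4 (S)-4-methylhexan-2-one
Product: 5 (2S,4S)-4-methylhexan-2-ol
Conditions: alcohol dehydrogenase ADH-A (Rhodococcus ruber), NADH (cat.), iPrOH (20% v/v), K2HPO4/KH2PO4 buffer pH 7.5, 30 °C
Reagents that add atoms: none
Why: Enzymatic Prelog reduction of a methyl ketone; hydride goes to the re face and sets the (2S) carbinol, while C4 is untouched.

**Step 3**
Reactants: 5 (2S,4S)-4-methylhexan-2-ol; 6 methyl 4,4-dimethoxybutanoate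
Product: 7 (2S,4S)-4-methylhexan-2-yl 4,4-dimethoxybutanoate
Conditions: 6 (3 equiv), Bu2SnO (10 mol%), toluene, reflux, 4 Å MS
Reagents that add atoms: methyl 4,4-dimethoxybutanoate (6), COC(=O)CCC(OC)OC
Why: Tin-catalysed transesterification under neutral conditions, driven by methanol removal; the acetal survives and the carbinol configuration is retained because the C–O bond is not broken.

**Step 4**
Reactants: 7 (2S,4S)-4-methylhexan-2-yl 4,4-dimethoxybutanoate
Product: 8 (E)-silyl ketene acetal of 7
Conditions: LiN(iPr)2, Me3SiCl, THF, −78 °C; pentane, filter, concentrate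
Reagents that add atoms: chlorotrimethylsilane, C[Si](C)(C)Cl
Why: Kinetic ester enolisation with in situ O-silylation (Ireland conditions); the ester alpha-carbon is the only acidic position.

**Step 5**
Reactants: 8 (E)-silyl ketene acetal of 7; 9 butane-2,3-dione
Product: 11 (2S,4S)-4-methylhexan-2-yl (2R,3R)-2-acetyl-5-hydroxy-2-methyltetrahydrofuran-3-carboxylate, via silyl aldol adduct 10 (not isolated)
Conditions: 9 (1.5 equiv), [Cu((R,R)-tBu-box)](OTf)2 (10 mol%), THF, −78 °C; then 1 M HCl, THF, rt
Reagents that add atoms: butane-2,3-dione (9), CC(=O)C(C)=O; water, O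
Why: Catalytic enantioselective Mukaiyama aldol to a 1,2-diketone chelated on the divalent copper bisoxazoline complex. Re-face attack sets (R) at the tertiary carbinol (the (S,S) catalyst gives (S) carbinols from pyruvates by si-face attack), and the open transition state gives the syn adduct, which sets (R) at the ester alpha-carbon. Aqueous acid then removes the silyl group and the acetal, and the hydroxy aldehyde closes to the lactol.

**Step 6**
Reactants: 11 lactol
Product: 12 (2S,4S)-4-methylhexan-2-yl (2R,3R)-2-acetyl-2-methyl-2,3-dihydrofuran-3-carboxylate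
Conditions: MsCl, Et3N, CH2Cl2, −20 °C to rt
Reagents that add atoms: none
Why: Anomeric mesylation and elimination (glycal-type synthesis) gives the cyclic enol ether; neither stereocentre is touched, and the tertiary oxygen is now masked as the enol ether oxygen.

**Step 7**
Reactants: 13 Meldrum's acid; 14 mono-tert-butyl fumarate
Product: 15 tert-butyl (E)-4-(2,2-dimethyl-4,6-dioxo-1,3-dioxan-5-ylidene)-4-hydroxybut-2-enoate
Conditions: DCC, DMAP, CH2Cl2, 0 °C to rt; aq. KHSO4 wash
Reagents that add atoms: mono-tert-butyl fumarate (14), OC(=O)/C=C/C(=O)OC(C)(C)C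
Why: C-acylation of Meldrum's acid with a carbodiimide-activated acid gives the enolised acyl Meldrum's acid, a standard thermal acylketene precursor; the (E) alkene is carried through.

**Step 8**
Reactants: 12 dihydrofuran; 15 acyl Meldrum's acid
Product: 20 (2S,4S)-4-methylhexan-2-yl (7R,8R)-3-[(E)-2-carboxyethenyl]-7-hydroxy-7-methyl-6-oxo-7,8-dihydro-6H-isochromene-8-carboxylate, via acylketene 16 (not isolated), via furopyranone acetal 17 (not isolated), via bridged aldol 18 (not isolated), via tert-butyl ester 19 (not isolated)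
Conditions: (a) 15 (1.05 equiv), toluene, 95 °C, 2 h, then evaporate; (b) LiN(SiMe3)2 (1.3 equiv), THF, −78 °C, 1 h; (c) CF3CO2H/CH2Cl2 (1:3), −78 °C to rt, 2 h
Reagents that add atoms: acyl Meldrum's acid (15), CC1(C)OC(=O)C(=C(O)/C=C/C(=O)OC(C)(C)C)C(=O)O1
Why: Proposed new method: thermolysis of 15 gives acylketene 16, which adds to the enol ether of 12 in the known acylketene hetero-Diels–Alder (the gamma-pyrone synthesis from acyl Meldrum's acids and vinyl ethers) on the face anti to the ester to give cis-fused acetal 17; in 17 C1 is still an sp3 acetal, so the kinetic lithium enolate of the methyl ketone can only add 1,2 to the vinylogous-ester carbonyl (Stork–Danheiser-type addition; the acetyl group and that carbonyl are cis on the tetrahydrofuran, whereas Dieckmann attack on the trans ester would need a trans-fused bicyclo[3.3.0] ring), closing the carbocycle as 18; acid then ionises the doubly allylic carbinol to give the C4a=C5 enone, eliminates the acetal C–O bond to release the C7 hydroxyl and the C1=C8a bond, and cleaves the tert-butyl ester, with C7 and C8 carried through unchanged.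

**Compound list**
1 | (S)-1-bromo-2-methylbutane | CC[C@H](C)CBr | starting material
2 | N-methoxy-N-methylacetamide | CC(=O)N(C)OC | starting material
3 | (S)-2-methylbutylmagnesium bromide | CC[C@H](C)C[Mg]Br | intermediate
4 | (S)-4-methylhexan-2-one | CC[C@H](C)CC(C)=O | intermediate
5 | (2S,4S)-4-methylhexan-2-ol | CC[C@H](C)C[C@H](C)O | intermediate
6 | methyl 4,4-dimethoxybutanoate | COC(=O)CCC(OC)OC | starting material
7 | (2S,4S)-4-methylhexan-2-yl 4,4-dimethoxybutanoate | CC[C@H](C)C[C@H](C)OC(=O)CCC(OC)OC | intermediate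
8 | (E)-silyl ketene acetal of 7: trimethylsilyl enol ether at the ester carbon, C=C to the former alpha-carbon, E major | CC[C@H](C)C[C@H](C)O/C(O[Si](C)(C)C)=C\CC(OC)OC | intermediate
9 | butane-2,3-dione (biacetyl) | CC(=O)C(C)=O | starting material
10 | (2S,4S)-4-methylhexan-2-yl (2R,3R)-2-(2,2-dimethoxyethyl)-3-methyl-4-oxo-3-(trimethylsilyloxy)pentanoate | CC[C@H](C)C[C@H](C)OC(=O)[C@H](CC(OC)OC)[C@@](C)(O[Si](C)(C)C)C(C)=O | intermediate
11 | (2S,4S)-4-methylhexan-2-yl (2R,3R)-2-acetyl-5-hydroxy-2-methyltetrahydrofuran-3-carboxylate (lactol, anomeric mixture) | CC[C@H](C)C[C@H](C)OC(=O)[C@@H]1CC(O)O[C@@]1(C)C(C)=O | intermediate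
12 | (2S,4S)-4-methylhexan-2-yl (2R,3R)-2-acetyl-2-methyl-2,3-dihydrofuran-3-carboxylate | CC[C@H](C)C[C@H](C)OC(=O)[C@@H]1C=CO[C@@]1(C)C(C)=O | intermediate
13 | Meldrum's acid (2,2-dimethyl-1,3-dioxane-4,6-dione) | CC1(C)OC(=O)CC(=O)O1 | starting material
14 | mono-tert-butyl fumarate ((E)-4-tert-butoxy-4-oxobut-2-enoic acid) | OC(=O)/C=C/C(=O)OC(C)(C)C | starting material
15 | tert-butyl (E)-4-(2,2-dimethyl-4,6-dioxo-1,3-dioxan-5-ylidene)-4-hydroxybut-2-enoate (acyl Meldrum's acid, enol form) | CC1(C)OC(=O)C(=C(O)/C=C/C(=O)OC(C)(C)C)C(=O)O1 | intermediate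
16 | tert-butyl (E)-4,6-dioxohexa-2,5-dienoate (acylketene) | O=C=CC(=O)/C=C/C(=O)OC(C)(C)C | intermediate
17 | (2S,4S)-4-methylhexan-2-yl (2R,3R,3aR,7aS)-2-acetyl-6-[(E)-3-tert-butoxy-3-oxoprop-1-enyl]-2-methyl-4-oxo-2,3,3a,7a-tetrahydro-4H-furo[2,3-b]pyran-3-carboxylate | CC[C@H](C)C[C@H](C)OC(=O)[C@@H]1[C@H]2C(=O)C=C(/C=C/C(=O)OC(C)(C)C)O[C@H]2O[C@@]1(C)C(C)=O | intermediate
18 | bridged aldol of 17: the acetyl CH3 carbon is bonded to the former pyranone carbonyl carbon, which now carries OH; this gives a new cyclohexanone ring bridged by the O–CH acetal (lithium alkoxide before the quench) | CC[C@H](C)C[C@H](C)OC(=O)[C@@H]1[C@H]2[C@]3(O)C=C(/C=C/C(=O)OC(C)(C)C)O[C@H]2O[C@@]1(C)C(=O)C3 | intermediate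
19 | (2S,4S)-4-methylhexan-2-yl (7R,8R)-3-[(E)-3-tert-butoxy-3-oxoprop-1-enyl]-7-hydroxy-7-methyl-6-oxo-7,8-dihydro-6H-isochromene-8-carboxylate | CC[C@H](C)C[C@H](C)OC(=O)[C@@H]1C2=COC(/C=C/C(=O)OC(C)(C)C)=CC2=CC(=O)[C@]1(C)O | intermediate
20 | (2S,4S)-4-methylhexan-2-yl (7R,8R)-3-[(E)-2-carboxyethenyl]-7-hydroxy-7-methyl-6-oxo-7,8-dihydro-6H-isochromene-8-carboxylate | CC[C@H](C)C[C@H](C)OC(=O)[C@@H]1C2=COC(/C=C/C(=O)O)=CC2=CC(=O)[C@]1(C)O | target

**Step count**
Total steps: 8. Longest linear sequence: 7 (steps 1, 2, 3, 4, 5, 6, 8); step 7 is a one-step side branch.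

**Three steps most likely to fail**

Step 8. The enolate may fail to add to the vinylogous-ester carbonyl of 17, or 17 may lose its acetal early to the free gamma-pyrone, whose unsubstituted C1 is then a competing Michael site. The final acid stage could also dehydrate the tertiary alcohol. The fallback sets out from 12 (with 15) and comes back at 19. Only the thermal cycloaddition is run, then TsOH·H2O in THF opens the acetal by beta-elimination to give the isolable gamma-pyrone alcohol F1. MeOTf O-methylates the pyrone carbonyl to the 4-methoxypyrylium triflate F2. 2,6-Lutidine then lets the ketone enol displace methoxide at C4 by addition–elimination; this is the known condensation of 4-alkoxypyrylium salts with C–H acids, and the loss of methanol is irreversible. The product is 19, and brief CF3CO2H gives 20.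

Step 5. An ester-derived silyl ketene acetal carrying an acetal is outside the usual thioester scope of this aldol, so enantioselectivity or syn selectivity may be lower. The fallback sets out from 6 and comes back at 10. Me2AlS-tBu (from AlMe3 and 2-methylpropane-2-thiol) converts 6 into the thioester F3. LiN(iPr)2/Me3SiCl gives the (Z)-silyl ketene thioacetal F4. The same copper catalyst with 9 gives the silylated syn aldol thioester F5. AgO2CCF3 with alcohol 5 then exchanges the thioester for the ester to give 10, which is hydrolysed to 11 as before.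

Step 7. The fumaroyl Meldrum's acid carries a doubly activated alkene and may suffer conjugate addition or decompose on isolation. The fallback sets out from 14 and comes back at 16. Carbonyldiimidazole activation of 14 and reaction with Mg(O2CCH2CO2tBu)2 (Masamune–Brooks chain extension) gives the beta-keto ester di-tert-butyl (E)-3-oxohex-4-enedioate F6. Heating F6 with 12 in toluene at 110 °C expels tert-butanol by retro-ene fragmentation of the tert-butyl beta-keto ester and generates acylketene 16 directly in the first stage of step 8.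

**Further compounds**
F1 | step 8 | (2S,4S)-4-methylhexan-2-yl (2R,3R)-2-{6-[(E)-3-tert-butoxy-3-oxoprop-1-enyl]-4-oxo-4H-pyran-3-yl}-3-hydroxy-3-methyl-4-oxopentanoate | CC[C@H](C)C[C@H](C)OC(=O)[C@H](C1=COC(/C=C/C(=O)OC(C)(C)C)=CC1=O)[C@@](C)(O)C(C)=O
F2 | step 8 | 4-methoxypyrylium trifluoromethanesulfonate of F1 (O-methylated at the pyrone carbonyl) | CC[C@H](C)C[C@H](C)OC(=O)[C@H](c1c[o+]c(/C=C/C(=O)OC(C)(C)C)cc1OC)[C@@](C)(O)C(C)=O.[O-]S(=O)(=O)C(F)(F)F
F3 | step 5 | S-tert-butyl 4,4-dimethoxybutanethioate | CC(C)(C)SC(=O)CCC(OC)OC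
F4 | step 5 | tert-butyl (Z)-4,4-dimethoxy-1-(trimethylsilyloxy)but-1-enyl sulfide | CC(C)(C)S/C(O[Si](C)(C)C)=C\CC(OC)OC
F5 | step 5 | S-tert-butyl (2R,3R)-2-(2,2-dimethoxyethyl)-3-methyl-4-oxo-3-(trimethylsilyloxy)pentanethioate | CC(C)(C)SC(=O)[C@H](CC(OC)OC)[C@@](C)(O[Si](C)(C)C)C(C)=O
F6 | step 7 | di-tert-butyl (E)-3-oxohex-4-enedioate | CC(C)(C)OC(=O)CC(=O)/C=C/C(=O)OC(C)(C)C
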